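Amounts first: you read [Pdt] and nothing else, and you are to say how much of it stands in a flask charged with far more Ptn than any earlier run.

| flask | Sbt | Ptn | Ctl | time |
|---|---|---|---|---|
| dusk | 0.600 M | 0.480 M | 0.00600 M |  |
| dawn | 0.600 M | 1.40 M | 0.00600 M |  |
| spring | 1.20 M | 0.480 M | 0.00600 M |  |
| midnight | 0.600 M | 0.480 M | 0.00900 M |  |
| autumn | 0.600 M | 3.50 M | 0.00600 M | 12 min |

| run | time / min | [Pdt] / M |
|---|---|---|
| dusk run | 0.48 | 0.027 |
| dusk run | 0.82 | 0.036 |
| dusk run | 1.4 | 0.061 |
| dusk run | 2.4 | 0.108 |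
| dusk run | 4.1 | 0.167 |
| dusk run | 7.0 | 0.252 |
| dusk run | 12 | 0.370 |
| dawn run | 0.48 | 0.020 |
| dawn run | 0.82 | 0.036 |
| dawn run | 1.4 | 0.059 |
| dawn run | 2.4 | 0.088 |
| dawn run | 4.1 | 0.126 |
| dawn run | 7.0 | 0.165 |
| dawn run | 12 | 0.199 |
| spring run | 0.48 | 0.027 |
| spring run | 0.82 | 0.045 |
| spring run | 1.4 | 0.072 |
| spring run | 2.4 | 0.125 |
| spring run | 4.1 | 0.205 |
| spring run | 7.0 | 0.340 |
| spring run | 12 | 0.402 |
| midnight run | 0.48 | 0.030 |
| midnight run | 0.82 | 0.050 |
| midnight run | 1.4 | 0.089 |
| midnight run | 2.4 | 0.148 |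
| midnight run | 4.1 | 0.236 |
| midnight run | 7.0 | 0.359 |
| midnight run | 12 | 0.402 |

(readings scatter by 0.003 M)

- Overall: Sbt + Ptn -> Pdt, with Ctl as catalyst.
- Constant volume, constant temperature.
- Readings of a species count what is bound in complexes too.
- An order is taken over about fifteen percent of the charge, up and down.

- order of the initial rate in [Ctl], near the charge of the dusk run, the rate being that where two percent of its Sbt are Pdt
- order of the initial rate in [Ptn], near the charge of the dusk run, the rate being that where two percent of its Sbt are Pdt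
- Pdt in the autumn run at 12 min, as a share of the Sbt charged

At 1.4 min the dusk run reads 0.061 M, the dawn run 0.059 M and the midnight run 0.089 M. From these I reckon an order of −0.0311 in [Ptn] and 0.932 in [Ctl].

Later the dawn run bends: its net rate from 7.0 min to 12 min is 0.00680 M min⁻¹, against 0.0421 M min⁻¹ early on. So compare two rates at one moment: making, taken as that early rate, and a loss I assume proportional to [Pdt][Ptn]. By the midpoint, 9.50 min, the early rate has made about 0.400 M, while the mean [Pdt] stands at 0.182 M. I assume that each Pdt lost takes a second Ptn, so about 0.781 M of Ptn is left, and the gap gives a drain constant of 0.249 M⁻¹ min⁻¹.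

In the autumn run Ptn stands in large excess, so this loss is pseudo-first-order, with a time of 1.15 min. Because that is much shorter than 12 min, [Pdt] should sit near the hold level, the [Pdt] at which loss equals making, which is the making rate over the drain constant times [Ptn]: 0.0484 M. I commit to 8.07 % of the Sbt charged.

The forecast gives 0.85, 0 and 17 %, a share higher than mine, and it reads the bend as “catalyst death roughly proportional to Ptn”.

The simulation gives 1.0, −0.0035 and 11.1 %.

    Ctl + Sbt → Ctl.Sbt (36.90 M⁻¹ min⁻¹)
    Ctl.Sbt + Ptn → E (1158 M⁻¹ min⁻¹)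
    E → Pdt + Ctl (201.6 min⁻¹)
    Ctl + Sbt ⇌ Ctl.Sbt', settled at all times (2.710 M⁻¹)
    Pdt + Ptn → Ofp (0.1530 M⁻¹ min⁻¹)

The bend appears in these steps as Pdt + Ptn → Ofp, with Ctl coming back from E. A fit with the main steps alone forecasts 54.6 % for the autumn run. The autumn flask holds 0.0668 M of Pdt, above the hold level of 0.0484 M. For the dusk run, its rate of 0.047 M min⁻¹ and its charged [Ptn] give a hold level of 0.390 M, and its reading at 12 min stands lower, at 0.370 M.

The data were generated by integration on assumed constants.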